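**Strategy**

Everything rests on cutting the piperidine at N1–C2 and C5–C6. C2 carries the future flavone ring A, a 2,4,6-trioxygenated benzene that stabilises a benzylic cation, and N1 carries only a methyl group; a strain-release (4+2) annulation of a racemic aryl cyclobutane-1,1-diester with N-methylmethanimine exploits both. In one operation a chiral magnesium Lewis acid opens the four-membered ring, forms both bonds, closes the piperidine, installs N-methyl and sets the (R)-centre by dynamic kinetic asymmetric control. The precursor is dimethyl 2-arylcyclobutane-1,1-dicarboxylate whose aryl group has benzyl ethers on the two flanking oxygens and an allyl ether on the para oxygen, the later pyranone O1.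

Key step: step 6

Assumption: the (S,S)-pybox ligand is taken to give the (R)-piperidine; if the sense of induction is the opposite, its enantiomer is used.

Remark: the para oxygen is carried as an allyl ether, not a silyl ether, because it must survive the hot, basic ester-removal steps; a phenol set free there would sit para to the benzylic amine and could racemise C2 through a quinone methide.

**Route**

Step 1
Reactants: 1 2,4,6-trihydroxybenzaldehyde
Product: 2 4-(allyloxy)-2,6-dihydroxybenzaldehyde
Conditions: allyl bromide (1.0 equiv), KHCO3, DMF, rt to 40 °C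
Reagents that add atoms: allyl bromide, C=CCBr
Why: Williamson O-alkylation, in which the 4-hydroxyl (para to the formyl group, the most acidic and the only one not hydrogen-bonded to the carbonyl) is the one ionised by the weak base, so one equivalent of allyl bromide should alkylate it selectively.

Step 2
Reactants: 2 4-(allyloxy)-2,6-dihydroxybenzaldehyde
Product: 3 4-(allyloxy)-2,6-bis(benzyloxy)benzaldehyde
Conditions: BnBr (2.5 equiv), K2CO3, DMF, 60 °C
Reagents that add atoms: benzyl bromide, BrCc1ccccc1
Why: Williamson etherification of the two chelated ortho hydroxyls, which needs the stronger base, excess benzyl bromide and warming, while the allyl ether is inert.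

Step 3
Reactants: 3 4-(allyloxy)-2,6-bis(benzyloxy)benzaldehyde
Product: 4 5-(allyloxy)-1,3-bis(benzyloxy)-2-ethenylbenzene
Conditions: Ph3PCH3Br, KOtBu, THF, 0 °C to rt; base-washed silica
Reagents that add atoms: methyltriphenylphosphonium bromide, C[P+](c1ccccc1)(c1ccccc1)c1ccccc1.[Br-]
Why: Wittig methylenation of a non-enolisable aryl aldehyde with the small unstabilised ylide, which tolerates the two ortho substituents.

Step 4
Reactants: 5 dimethyl malonate
Product: 6 dimethyl 2-methylidenepropanedioate
Conditions: (CH2O)n, diisopropylammonium trifluoroacetate, TFA (cat.), THF, reflux; used at once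
Reagents that add atoms: paraformaldehyde (as formaldehyde), C=O
Why: Knoevenagel-type α-methylenation (Mannich aminomethylation followed by loss of the amine), with the product used fresh because it polymerises on standing.

Step 5
Reactants: 4 5-(allyloxy)-1,3-bis(benzyloxy)-2-ethenylbenzene; 6 dimethyl 2-methylidenepropanedioate
Product: 7 dimethyl 2-[4-(allyloxy)-2,6-bis(benzyloxy)phenyl]cyclobutane-1,1-dicarboxylate (racemic)
Conditions: Sc(OTf)3 (2 mol%), 6 (1.3 equiv), CH2Cl2, −78 °C; Et3N quench at −78 °C
Reagents that add atoms: none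
Why: Lewis acid-catalysed stepwise (2+2) cycloaddition in which the styrene terminus adds to the Sc-bound methylidenemalonate and the benzylic cation/malonate zwitterion collapses to the cyclobutane, polarity placing the aryl-bearing carbon next to the diester carbon; the new stereocentre is racemic, which is of no consequence because the next step equilibrates it.

Step 6
Reactants: 7 dimethyl 2-[4-(allyloxy)-2,6-bis(benzyloxy)phenyl]cyclobutane-1,1-dicarboxylate (racemic); 8 1,3,5-trimethyl-1,3,5-triazinane
Product: 10 dimethyl (6R)-6-[4-(allyloxy)-2,6-bis(benzyloxy)phenyl]-1-methylpiperidine-3,3-dicarboxylate, via N-methylmethanimine 9 (not isolated)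
Conditions: MgI2 (10 mol%), 2,6-bis[(4S)-4-tert-butyl-4,5-dihydro-1,3-oxazol-2-yl]-4-chloropyridine (12 mol%), 8 (0.5 equiv), 4 Å MS, CCl4, rt; filtration through basic alumina as soon as 7 is consumed
Reagents that add atoms: none
Why: Proposed new method: the MgI2–pybox complex chelates the two esters of 7 and, with the push of the 2,4,6-trioxygenated ring, loosens the C1–C2 bond to a contact benzylic cation/magnesium malonate ion pair through which the two enantiomers of 7 interconvert; the nitrogen of N-methylmethanimine 9, released from 8 by the Lewis acid, attacks the benzylic carbon and the malonate then adds to the new iminium carbon. The closest known reactions are Lewis acid (4+2) annulations of donor–acceptor cyclobutanes with aldehydes and aldimines and the MgI2/pybox dynamic kinetic asymmetric (3+2) annulation of aryl cyclopropane diesters with aldimines. The piperidine ring closes by a 6-endo-trig Mannich addition of the malonate (enolexo) onto the iminium carbon. The single stereocentre, (R) at the aryl-bearing carbon, is set in the C–N bond-forming event by the chiral magnesium complex (catalyst control), which lets one enantiomer of the equilibrating substrate react faster. The step needs enantioselection under Curtin–Hammett conditions and uptake of only one imine unit; the very strong aryl donor secures racemisation of 7 that is fast relative to capture, and the short contact time with a basic quench keeps 10 from re-ionising at its benzylic C–N bond.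

Step 7
Reactants: 10 dimethyl (6R)-6-[4-(allyloxy)-2,6-bis(benzyloxy)phenyl]-1-methylpiperidine-3,3-dicarboxylate
Product: 11 methyl (6R)-6-[4-(allyloxy)-2,6-bis(benzyloxy)phenyl]-1-methylpiperidine-3-carboxylate (both C3 epimers)
Conditions: LiCl, H2O, DMSO, 140 °C
Reagents that add atoms: none
Why: Krapcho dealkoxycarbonylation (SN2 demethylation by chloride, then loss of CO2 from the malonate half-carboxylate) in a non-acidic medium, so the benzylic C–N bond should not ionise, the fully etherified arene cannot form a quinone methide, and the new C3 centre, formed as both epimers, is removed later.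

Step 8
Reactants: 11 methyl (6R)-6-[4-(allyloxy)-2,6-bis(benzyloxy)phenyl]-1-methylpiperidine-3-carboxylate (both C3 epimers)
Product: 12 (6R)-6-[4-(allyloxy)-2,6-bis(benzyloxy)phenyl]-1-methylpiperidine-3-carboxylic acid (both C3 epimers)
Conditions: LiOH, THF/MeOH/H2O, rt; AcOH to pH 7 at 0 °C
Reagents that add atoms: lithium hydroxide, [Li+].[OH-]
Why: Ester saponification by acyl substitution with hydroxide, in which C6 is not enolisable and the cold neutralisation to pH 7 avoids holding the amino acid in strong acid.

Step 9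
Reactants: 12 (6R)-6-[4-(allyloxy)-2,6-bis(benzyloxy)phenyl]-1-methylpiperidine-3-carboxylic acid (both C3 epimers)
Product: 14 (2R)-2-[4-(allyloxy)-2,6-bis(benzyloxy)phenyl]-1-methylpiperidine, via Barton thiohydroxamate ester 13 (not isolated)
Conditions: N-hydroxypyridine-2-thione, DCC, DMAP (cat.), CH2Cl2, 0 °C to rt, dark; then t-BuSH, hν (tungsten lamp), rt
Reagents that add atoms: none
Why: Barton reductive decarboxylation, in which the thiohydroxamate ester fragments under visible light in a radical chain, CO2 is lost and the secondary piperidin-3-yl radical takes hydrogen from the thiol, which erases the C3 centre and leaves the aryl-bearing stereocentre untouched.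

Step 10
Reactants: 14 (2R)-2-[4-(allyloxy)-2,6-bis(benzyloxy)phenyl]-1-methylpiperidine
Product: 15 3,5-bis(benzyloxy)-4-[(2R)-1-methylpiperidin-2-yl]phenol
Conditions: Pd(PPh3)4 (5 mol%), morpholine, THF, rt, under argon
Reagents that add atoms: none
Why: Tsuji–Trost deallylation, in which zerovalent palladium ionises the aryl allyl ether to a π-allyl complex that morpholine captures under neutral conditions, leaving the benzyl ethers and the benzylic amine alone.

Step 11
Reactants: 15 3,5-bis(benzyloxy)-4-[(2R)-1-methylpiperidin-2-yl]phenol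
Product: 17 2,4-bis(benzyloxy)-6-hydroxy-3-[(2R)-1-methylpiperidin-2-yl]benzaldehyde, via hydroxymethyl phenol 16 (not isolated)
Conditions: MgCl2, Et3N, (CH2O)n, MeCN, 70 °C; aq. NH4Cl work-up
Reagents that add atoms: paraformaldehyde (as formaldehyde), C=O
Why: Casnati–Skattebøl ortho-formylation, in which the magnesium phenoxide delivers formaldehyde to the ortho carbon and hydroxymethyl phenol 16 is oxidised by a second formaldehyde through hydride transfer; the two ortho positions are equivalent by symmetry and the medium is basic, so one aldehyde should result without acid exposure of the benzylic amine.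

Step 12
Reactants: 17 2,4-bis(benzyloxy)-6-hydroxy-3-[(2R)-1-methylpiperidin-2-yl]benzaldehyde
Product: 18 1-{2,4-bis(benzyloxy)-6-hydroxy-3-[(2R)-1-methylpiperidin-2-yl]phenyl}-3-phenylprop-2-yn-1-ol (both carbinol epimers)
Conditions: PhC≡CH (3.3 equiv), n-BuLi (3.1 equiv), THF, −78 °C; then 17, −78 to 0 °C; aq. NH4Cl
Reagents that add atoms: phenylacetylene, C#Cc1ccccc1
Why: 1,2-Addition of lithium phenylacetylide to the aldehyde after the first equivalent has deprotonated the phenol; the new carbinol centre is uncontrolled and is destroyed in the next step.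

Step 13
Reactants: 18 1-{2,4-bis(benzyloxy)-6-hydroxy-3-[(2R)-1-methylpiperidin-2-yl]phenyl}-3-phenylprop-2-yn-1-ol (both carbinol epimers)
Product: 21 5,7-bis(benzyloxy)-6-[(2R)-1-methylpiperidin-2-yl]-2-phenyl-4H-chromen-4-one, via hydroxyaryl ynone 19 (not isolated), via diethylamino enone 20 (not isolated)
Conditions: MnO2, CH2Cl2, rt; filter; filtrate + Et2NH, EtOH, 40 °C
Reagents that add atoms: none
Why: MnO2 oxidation of the benzylic–propargylic alcohol to ynone 19, conjugate addition of diethylamine to give enaminone 20, then addition–elimination by the ortho hydroxyl, a 6-endo closure that forms the flavone and excludes the 5-exo aurone pathway; only the oxygen para to the piperidine is free, so the 6-substituted flavone should be the sole regioisomer.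

Step 14
Reactants: 21 5,7-bis(benzyloxy)-6-[(2R)-1-methylpiperidin-2-yl]-2-phenyl-4H-chromen-4-one
Product: 22 5,7-dihydroxy-6-[(2R)-1-methylpiperidin-2-yl]-2-phenyl-4H-chromen-4-one
Conditions: H2 (1 atm), 10% Pd/C, EtOAc/MeOH, rt; stopped at full conversion
Reagents that add atoms: none
Why: Catalytic hydrogenolysis of the two aryl benzyl ethers, which is expected to be much faster than reduction of the chromone C2–C3 bond or cleavage of the ring C–N bond of the unprotonated amine, in a neutral medium that protects the stereocentre.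

**Compound list**

1 | 2,4,6-trihydroxybenzaldehyde | O=Cc1c(O)cc(O)cc1O | starting material
2 | 4-(allyloxy)-2,6-dihydroxybenzaldehyde | O=Cc1c(O)cc(OCC=C)cc1O | intermediate
3 | 4-(allyloxy)-2,6-bis(benzyloxy)benzaldehyde | O=Cc1c(OCc2ccccc2)cc(OCC=C)cc1OCc1ccccc1 | intermediate
4 | 5-(allyloxy)-1,3-bis(benzyloxy)-2-ethenylbenzene | C=Cc1c(OCc2ccccc2)cc(OCC=C)cc1OCc1ccccc1 | intermediate
5 | dimethyl malonate | COC(=O)CC(=O)OC | starting material
6 | dimethyl 2-methylidenepropanedioate | C=C(C(=O)OC)C(=O)OC | intermediate
7 | dimethyl 2-[4-(allyloxy)-2,6-bis(benzyloxy)phenyl]cyclobutane-1,1-dicarboxylate (racemic) | COC(=O)C1(C(=O)OC)CCC1c1c(OCc2ccccc2)cc(OCC=C)cc1OCc1ccccc1 | intermediate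
8 | 1,3,5-trimethyl-1,3,5-triazinane | CN1CN(C)CN(C)C1 | starting material
9 | N-methylmethanimine (not isolated) | C=NC | intermediate
10 | dimethyl (6R)-6-[4-(allyloxy)-2,6-bis(benzyloxy)phenyl]-1-methylpiperidine-3,3-dicarboxylate | CN1CC(C(=O)OC)(C(=O)OC)CC[C@@H]1c1c(OCc2ccccc2)cc(OCC=C)cc1OCc1ccccc1 | intermediate
11 | methyl (6R)-6-[4-(allyloxy)-2,6-bis(benzyloxy)phenyl]-1-methylpiperidine-3-carboxylate (both C3 epimers) | CN1CC(C(=O)OC)CC[C@@H]1c1c(OCc2ccccc2)cc(OCC=C)cc1OCc1ccccc1 | intermediate
12 | (6R)-6-[4-(allyloxy)-2,6-bis(benzyloxy)phenyl]-1-methylpiperidine-3-carboxylic acid (both C3 epimers) | CN1CC(C(=O)O)CC[C@@H]1c1c(OCc2ccccc2)cc(OCC=C)cc1OCc1ccccc1 | intermediate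
13 | 2-thioxopyridin-1(2H)-yl (6R)-6-[4-(allyloxy)-2,6-bis(benzyloxy)phenyl]-1-methylpiperidine-3-carboxylate (not isolated) | CN1CC(C(=O)On2ccccc2=S)CC[C@@H]1c1c(OCc2ccccc2)cc(OCC=C)cc1OCc1ccccc1 | intermediate
14 | (2R)-2-[4-(allyloxy)-2,6-bis(benzyloxy)phenyl]-1-methylpiperidine | CN1CCCC[C@@H]1c1c(OCc2ccccc2)cc(OCC=C)cc1OCc1ccccc1 | intermediate
15 | 3,5-bis(benzyloxy)-4-[(2R)-1-methylpiperidin-2-yl]phenol | CN1CCCC[C@@H]1c1c(OCc2ccccc2)cc(O)cc1OCc1ccccc1 | intermediate
16 | 3,5-bis(benzyloxy)-2-(hydroxymethyl)-4-[(2R)-1-methylpiperidin-2-yl]phenol (not isolated) | CN1CCCC[C@@H]1c1c(OCc2ccccc2)cc(O)c(CO)c1OCc1ccccc1 | intermediate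
17 | 2,4-bis(benzyloxy)-6-hydroxy-3-[(2R)-1-methylpiperidin-2-yl]benzaldehyde | CN1CCCC[C@@H]1c1c(OCc2ccccc2)cc(O)c(C=O)c1OCc1ccccc1 | intermediate
18 | 1-{2,4-bis(benzyloxy)-6-hydroxy-3-[(2R)-1-methylpiperidin-2-yl]phenyl}-3-phenylprop-2-yn-1-ol (both carbinol epimers) | CN1CCCC[C@@H]1c1c(OCc2ccccc2)cc(O)c(C(O)C#Cc2ccccc2)c1OCc1ccccc1 | intermediate
19 | 1-{2,4-bis(benzyloxy)-6-hydroxy-3-[(2R)-1-methylpiperidin-2-yl]phenyl}-3-phenylprop-2-yn-1-one (not isolated) | CN1CCCC[C@@H]1c1c(OCc2ccccc2)cc(O)c(C(=O)C#Cc2ccccc2)c1OCc1ccccc1 | intermediate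
20 | (2E)-1-{2,4-bis(benzyloxy)-6-hydroxy-3-[(2R)-1-methylpiperidin-2-yl]phenyl}-3-(diethylamino)-3-phenylprop-2-en-1-one (not isolated) | CN1CCCC[C@@H]1c1c(OCc2ccccc2)cc(O)c(C(=O)/C=C(/N(CC)CC)c2ccccc2)c1OCc1ccccc1 | intermediate
21 | 5,7-bis(benzyloxy)-6-[(2R)-1-methylpiperidin-2-yl]-2-phenyl-4H-chromen-4-one | CN1CCCC[C@@H]1c1c(OCc2ccccc2)cc2oc(-c3ccccc3)cc(=O)c2c1OCc1ccccc1 | intermediate
22 | 5,7-dihydroxy-6-[(2R)-1-methylpiperidin-2-yl]-2-phenyl-4H-chromen-4-one | CN1CCCC[C@@H]1c1c(O)cc2oc(-c3ccccc3)cc(=O)c2c1O | target

**Step count**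

Total steps: 14. Longest linear sequence: 13 steps (steps 1–3 and 5–14, from 1 to 22); step 4 is a one-step side branch.

**Steps most likely to fail**

Step 6 (key step, new method). Four things may go wrong:
- the basic triazinane or the imine may tie up the magnesium centre and stop turnover;
- two imine units may be taken up, giving an eight-membered aminal ring;
- the zwitterion may lose a proton to an open-chain alkene;
- reversible ionisation of the product at its benzylic C–N bond may erode the enantiomeric purity.

The fallback uses known chemistry, sets out from aldehyde 3 and comes back at 14, bypassing steps 3–9. Condensation of 3 with (S)-2-methylpropane-2-sulfinamide (Ti(OEt)4, THF) should give (S,E)-N-{[4-(allyloxy)-2,6-bis(benzyloxy)phenyl]methylidene}-2-methylpropane-2-sulfinamide F1. Addition of Cl(CH2)4MgBr in CH2Cl2 at −48 °C, through the usual six-membered chelate transition state, should give (S)-N-{(1R)-1-[4-(allyloxy)-2,6-bis(benzyloxy)phenyl]-5-chloropentyl}-2-methylpropane-2-sulfinamide F2. KN(SiMe3)2 in THF closes the ring by N-alkylation to (2R)-2-[4-(allyloxy)-2,6-bis(benzyloxy)phenyl]-1-[(S)-2-methylpropane-2-sulfinyl]piperidine F3. Brief HCl in MeOH at 0 °C, followed at once by basification, removes the auxiliary to give (2R)-2-[4-(allyloxy)-2,6-bis(benzyloxy)phenyl]piperidine F4. Reductive methylation (aqueous CH2O, NaBH(OAc)3) then gives 14.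

Step 5. The very electron-rich styrene may oligomerise cationically, or the Lewis acid may re-open the cyclobutane, with proton loss to an open-chain alkenyl malonate. The fallback builds the four-membered ring by malonate alkylation without a Lewis acid; it sets out from aldehyde 3 (with dimethyl malonate 5) and comes back at 7. CH2=CHMgBr adds to 3 to give 1-[4-(allyloxy)-2,6-bis(benzyloxy)phenyl]prop-2-en-1-ol F5. MnO2 oxidises it to 1-[4-(allyloxy)-2,6-bis(benzyloxy)phenyl]prop-2-en-1-one F6. Michael addition of 5 (catalytic NaOMe, MeOH) gives dimethyl 2-{3-[4-(allyloxy)-2,6-bis(benzyloxy)phenyl]-3-oxopropyl}propanedioate F7. NaBH4 at 0 °C gives dimethyl 2-{3-[4-(allyloxy)-2,6-bis(benzyloxy)phenyl]-3-hydroxypropyl}propanedioate F8, which is used crude and cold to limit lactonisation. Mitsunobu-type dehydration (Bu3P, N,N,N',N'-tetramethylazodicarboxamide, toluene) should then close the ring to 7: the activated benzylic oxygen leaves and the malonate carbon captures the benzylic centre. This last closure is the least precedented part of the fallback.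

Step 14. The C2–C3 double bond of the pyranone may be reduced, or the benzylic C–N bond hydrogenolysed, alongside debenzylation. The fallback replaces hydrogenolysis by Lewis-acid dealkylation: from 21, BCl3 with pentamethylbenzene as benzyl-cation scavenger in CH2Cl2 at −78 °C, quenched cold with MeOH and NaHCO3, should give 22 directly. It makes no new compound (F0).

**Further compounds**

F1 | step 6 | (S,E)-N-{[4-(allyloxy)-2,6-bis(benzyloxy)phenyl]methylidene}-2-methylpropane-2-sulfinamide | CC(C)(C)[S@](=O)/N=C/c1c(OCc2ccccc2)cc(OCC=C)cc1OCc1ccccc1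
F2 | step 6 | (S)-N-{(1R)-1-[4-(allyloxy)-2,6-bis(benzyloxy)phenyl]-5-chloropentyl}-2-methylpropane-2-sulfinamide | CC(C)(C)[S@](=O)N[C@H](CCCCCl)c1c(OCc2ccccc2)cc(OCC=C)cc1OCc1ccccc1
F3 | step 6 | (2R)-2-[4-(allyloxy)-2,6-bis(benzyloxy)phenyl]-1-[(S)-2-methylpropane-2-sulfinyl]piperidine | CC(C)(C)[S@](=O)N1CCCC[C@@H]1c1c(OCc2ccccc2)cc(OCC=C)cc1OCc1ccccc1
F4 | step 6 | (2R)-2-[4-(allyloxy)-2,6-bis(benzyloxy)phenyl]piperidine | N1CCCC[C@@H]1c1c(OCc2ccccc2)cc(OCC=C)cc1OCc1ccccc1
F5 | step 5 | 1-[4-(allyloxy)-2,6-bis(benzyloxy)phenyl]prop-2-en-1-ol (racemic) | C=CC(O)c1c(OCc2ccccc2)cc(OCC=C)cc1OCc1ccccc1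
F6 | step 5 | 1-[4-(allyloxy)-2,6-bis(benzyloxy)phenyl]prop-2-en-1-one | C=CC(=O)c1c(OCc2ccccc2)cc(OCC=C)cc1OCc1ccccc1
F7 | step 5 | dimethyl 2-{3-[4-(allyloxy)-2,6-bis(benzyloxy)phenyl]-3-oxopropyl}propanedioate | COC(=O)C(CCC(=O)c1c(OCc2ccccc2)cc(OCC=C)cc1OCc1ccccc1)C(=O)OC
F8 | step 5 | dimethyl 2-{3-[4-(allyloxy)-2,6-bis(benzyloxy)phenyl]-3-hydroxypropyl}propanedioate (racemic) | COC(=O)C(CCC(O)c1c(OCc2ccccc2)cc(OCC=C)cc1OCc1ccccc1)C(=O)OC
F0 | step 14 | none | none
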